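**Retrosynthetic overview**

- The strategy rests on the trisubstituted E-alkene C3=C4, whose methyl sits on C4 and which is joined through C5 to the oxygen-bearing C6. Read backwards, C3≡C4 is the terminal alkyne of a homopropargylic alcohol, so C4–CH3 and C2–C3 are cut in one operation (methylalumination, then alkenyl–alkyl coupling with 3-(2-iodoethyl)furan). The acetate goes on last.
- The alkynol (4R,6S)-9-(furan-3-yl)-6-methylnon-1-yn-4-ol comes from (S)-6-(furan-3-yl)-3-methylhexanal by catalyst-controlled allenylboration, which sets C6 of the target.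
- The aldehyde comes from (S)-citronellol, which supplies C8 and its methyl group. The alkene is cleaved by ozonolysis before any furan is present, and the C11–furan bond is made by sp3–sp2 Negishi coupling with 3-bromofuran.
- 3-(2-Iodoethyl)furan comes from 3-bromofuran and ethylene oxide.
- Ring formation: none. Both furan rings are bought as 3-bromofuran and carried through intact.

Key step: step 10

Remark on the chemistry: locants of the target chain are used throughout (furans on C1 and C11, alkene C3=C4, acetoxy carbon C6, methyl stereocentre C8). (S)-Citronellol of high enantiomeric purity is assumed. The (S)-phosphoric acid in step 7 is chosen on the assumption that the (R)-acid sends allyl- and allenylboronates to the Re face of aldehydes.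

**Route**

Step 1
Reactants: 1 (S)-citronellol [(3S)-3,7-dimethyloct-6-en-1-ol]
Product: 2 (S)-tert-butyl[(3,7-dimethyloct-6-en-1-yl)oxy]dimethylsilane
Conditions: TBSCl, imidazole, DMF, 0 °C → rt
Reagents that add atoms: tert-butyldimethylsilyl chloride, CC(C)(C)[Si](C)(C)Cl
Why: Standard silylation of a primary alcohol (silyl ether protection) keeps the two chain ends distinguishable after the ozonolysis and does not touch the stereocentre.

Step 2
Reactants: 2 (S)-tert-butyl[(3,7-dimethyloct-6-en-1-yl)oxy]dimethylsilane
Product: 4 (S)-6-[(tert-butyldimethylsilyl)oxy]-4-methylhexan-1-ol, via aldehyde 3 (not isolated)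
Conditions: O3, CH2Cl2/MeOH, −78 °C; then NaBH4, −78 °C → rt
Reagents that add atoms: ozone, [O-][O+]=O
Why: Reductive ozonolysis cleaves the trisubstituted alkene and reduces the resulting aldehyde in the same flask to the primary alcohol, while the silyl ether and the remote stereocentre should be unaffected.

Step 3
Reactants: 4 (S)-6-[(tert-butyldimethylsilyl)oxy]-4-methylhexan-1-ol
Product: 5 (S)-tert-butyl[(6-iodo-3-methylhexyl)oxy]dimethylsilane
Conditions: I2, PPh3, imidazole, CH2Cl2, 0 °C → rt
Reagents that add atoms: iodine, II
Why: Appel-type iodination converts the primary alcohol into the iodide by SN2 displacement at a non-stereogenic carbon, and the imidazole buffer protects the silyl ether.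

Step 4
Reactants: 5 (S)-tert-butyl[(6-iodo-3-methylhexyl)oxy]dimethylsilane; 6 3-bromofuran
Product: 8 (S)-tert-butyl{[6-(furan-3-yl)-3-methylhexyl]oxy}dimethylsilane, via alkylzinc iodide 7 (not isolated)
Conditions: Zn (activated with BrCH2CH2Br and Me3SiCl), LiCl, THF, 40 °C; then 6, Pd(OAc)2 (2 mol%), 2-dicyclohexylphosphino-2',6'-dimethoxybiphenyl (SPhos, 4 mol%), THF, rt → 50 °C
Reagents that add atoms: none
Why: Zinc insertion into the primary C–I bond followed by Negishi sp3–sp2 coupling with the heteroaryl bromide should form the C11–furan bond, the bulky biarylphosphine favouring reductive elimination over β-hydride elimination.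

Step 5
Reactants: 8 (S)-tert-butyl{[6-(furan-3-yl)-3-methylhexyl]oxy}dimethylsilane
Product: 9 (S)-6-(furan-3-yl)-3-methylhexan-1-ol
Conditions: Bu4NF, THF, 0 °C → rt
Reagents that add atoms: none
Why: Fluoride-mediated desilylation frees the primary alcohol under non-acidic conditions that spare the acid-sensitive furan.

Step 6
Reactants: 9 (S)-6-(furan-3-yl)-3-methylhexan-1-ol
Product: 10 (S)-6-(furan-3-yl)-3-methylhexanal
Conditions: Dess–Martin periodinane, CH2Cl2, 0 °C → rt; aq. NaHCO3/Na2S2O3 work-up
Reagents that add atoms: none
Why: Dess–Martin oxidation should stop cleanly at the aldehyde and leave the furan alone, and the stereocentre is β to the carbonyl and so cannot epimerise.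

Step 7
Reactants: 10 (S)-6-(furan-3-yl)-3-methylhexanal; 11 allenylboronic acid pinacol ester [4,4,5,5-tetramethyl-2-(propa-1,2-dien-1-yl)-1,3,2-dioxaborolane]
Product: 13 (4R,6S)-9-(furan-3-yl)-6-methylnon-1-yn-4-ol, via pinacol borate ester 12 (not isolated)
Conditions: (S)-3,3'-bis(2,4,6-triisopropylphenyl)-1,1'-binaphthyl-2,2'-diyl hydrogen phosphate (10 mol%), 4 Å MS, toluene, −20 °C; then aq. NaHCO3
Reagents that add atoms: none
Why: Chiral phosphoric acid-catalysed allenylboration (asymmetric propargylation) passes through a closed six-membered SE2' transition state that can give only the homopropargylic regioisomer, and the (S)-configured acid should direct attack to the Si face of the aldehyde to set the new carbinol centre as R, with little bias expected from the remote methyl centre.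

Step 8
Reactants: 6 3-bromofuran; 14 ethylene oxide
Product: 17 2-(furan-3-yl)ethan-1-ol, via furan-3-yllithium 15 (not isolated), via lithium alkoxytrifluoroborate 16 (not isolated)
Conditions: n-BuLi, THF, −78 °C; then 14, BF3·OEt2, −78 °C; then H2O
Reagents that add atoms: none
Why: Bromine–lithium exchange gives furan-3-yllithium, which is kept at −78 °C so that it does not isomerise to the 2-lithio species, and Lewis acid-promoted epoxide opening then adds the two-carbon hydroxyethyl arm.

Step 9
Reactants: 17 2-(furan-3-yl)ethan-1-ol
Product: 18 3-(2-iodoethyl)furan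
Conditions: I2, PPh3, imidazole, CH2Cl2, 0 °C → rt, dark
Reagents that add atoms: iodine, II
Why: Appel-type iodination of the primary alcohol under buffered conditions is tolerated by the furan, and the iodide is used promptly.

Step 10
Reactants: 13 (4R,6S)-9-(furan-3-yl)-6-methylnon-1-yn-4-ol; 19 trimethylaluminium; 18 3-(2-iodoethyl)furan
Product: 24 (3E,6R,8S)-1,11-di(furan-3-yl)-4,8-dimethylundec-3-en-6-ol, via aluminium alkoxide 20 (not isolated), via alkenylalane 21 (not isolated), via alkenylzinc chloride 22 (not isolated), via aluminium alkoxide of the coupled alkenol 23 (not isolated)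
Conditions: AlMe3 (3 equiv), Cp2ZrCl2 (0.25 equiv), CH2Cl2, 0 °C → rt; volatiles removed in vacuo; ZnCl2 (1.5 equiv), THF, 0 °C; then 18 (2 equiv), Pd2(dba)3 (2 mol%), tricyclopentylphosphine (8 mol%), N-methylimidazole, THF/NMP, 80 °C; aq. KNaC4H4O6 work-up
Reagents that add atoms: none
Why: AlMe3 first converts the hydroxyl into its dimethylaluminium alkoxide, and the methylzirconocene species formed from Cp2ZrCl2 and AlMe3 then adds CH3 and metal syn across the terminal alkyne, CH3 to the internal carbon C4 and the metal to the terminal carbon C3, with exchange from zirconium to aluminium closing the cycle (zirconium-catalysed methylalumination, a reaction known for homopropargylic alcohols). ZnCl2 turns the (E)-alkenylalane into the alkenylzinc chloride, zerovalent palladium carrying the bulky, electron-rich trialkylphosphine inserts into the primary C–I bond of 18, and transmetalation and reductive elimination form C2–C3; the closest known reaction type is the Negishi coupling of alkenylzinc halides with unactivated primary alkyl iodides, used here on an alkenylmetal taken directly from the carboalumination. No ring is closed and no stereocentre is created; the only new stereo-element is the C3=C4 geometry, which follows from the syn addition and from retention at the sp2 carbon during transmetalation and reductive elimination, so that C2 ends up cis to the C4 methyl and trans to C5, which is E. The regiochemistry is secured by the terminal alkyne, since the metal goes to the unhindered CH terminus. The excess AlMe3 is stripped off before the coupling so that methyl transfer to palladium does not compete, and donor solvents are used from the transmetalation onwards to hold back alkoxide-assisted E-to-Z isomerisation of the alkenylmetal. C6 and C8 take part in no bond change and keep their configuration.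

Step 11
Reactants: 24 (3E,6R,8S)-1,11-di(furan-3-yl)-4,8-dimethylundec-3-en-6-ol
Product: 25 (3E,6R,8S)-1,11-di(furan-3-yl)-4,8-dimethylundec-3-en-6-yl acetate
Conditions: Ac2O, pyridine, 4-dimethylaminopyridine (cat.), CH2Cl2, 0 °C → rt
Reagents that add atoms: acetic anhydride, CC(=O)OC(C)=O
Why: Nucleophile-catalysed O-acylation of the secondary alcohol leaves the C6–O bond intact, so the configuration at C6 is retained.

**Compound list**

1 | (S)-citronellol, (3S)-3,7-dimethyloct-6-en-1-ol | C[C@@H](CCC=C(C)C)CCO | starting material
2 | (S)-tert-butyl[(3,7-dimethyloct-6-en-1-yl)oxy]dimethylsilane | C[C@@H](CCC=C(C)C)CCO[Si](C)(C)C(C)(C)C | intermediate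
3 | (S)-6-[(tert-butyldimethylsilyl)oxy]-4-methylhexanal | C[C@@H](CCC=O)CCO[Si](C)(C)C(C)(C)C | intermediate
4 | (S)-6-[(tert-butyldimethylsilyl)oxy]-4-methylhexan-1-ol | C[C@@H](CCCO)CCO[Si](C)(C)C(C)(C)C | intermediate
5 | (S)-tert-butyl[(6-iodo-3-methylhexyl)oxy]dimethylsilane | C[C@@H](CCCI)CCO[Si](C)(C)C(C)(C)C | intermediate
6 | 3-bromofuran | Brc1ccoc1 | starting material
7 | {(4S)-6-[(tert-butyldimethylsilyl)oxy]-4-methylhexyl}zinc iodide | C[C@@H](CCC[Zn]I)CCO[Si](C)(C)C(C)(C)C | intermediate
8 | (S)-tert-butyl{[6-(furan-3-yl)-3-methylhexyl]oxy}dimethylsilane | C[C@@H](CCCc1ccoc1)CCO[Si](C)(C)C(C)(C)C | intermediate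
9 | (S)-6-(furan-3-yl)-3-methylhexan-1-ol | C[C@@H](CCCc1ccoc1)CCO | intermediate
10 | (S)-6-(furan-3-yl)-3-methylhexanal | C[C@@H](CCCc1ccoc1)CC=O | intermediate
11 | allenylboronic acid pinacol ester | C=C=CB1OC(C)(C)C(C)(C)O1 | starting material
12 | 2-{[(4R,6S)-9-(furan-3-yl)-6-methylnon-1-yn-4-yl]oxy}-4,4,5,5-tetramethyl-1,3,2-dioxaborolane | CC1(C)OB(O[C@@H](CC#C)C[C@@H](C)CCCc2ccoc2)OC1(C)C | intermediate
13 | (4R,6S)-9-(furan-3-yl)-6-methylnon-1-yn-4-ol | O[C@@H](CC#C)C[C@@H](C)CCCc1ccoc1 | intermediate
14 | ethylene oxide | C1CO1 | starting material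
15 | furan-3-yllithium | [Li]c1ccoc1 | intermediate
16 | lithium trifluoro[2-(furan-3-yl)ethoxy]borate | [Li+].F[B-](F)(F)OCCc1ccoc1 | intermediate
17 | 2-(furan-3-yl)ethan-1-ol | OCCc1ccoc1 | intermediate
18 | 3-(2-iodoethyl)furan | ICCc1ccoc1 | intermediate
19 | trimethylaluminium | C[Al](C)C | starting material
20 | dimethylaluminium (4R,6S)-9-(furan-3-yl)-6-methylnon-1-yn-4-olate | C[Al](C)O[C@@H](CC#C)C[C@@H](C)CCCc1ccoc1 | intermediate
21 | dimethylaluminium (1E,4R,6S)-1-(dimethylalumanyl)-9-(furan-3-yl)-2,6-dimethylnon-1-en-4-olate | C[Al](C)O[C@@H](C/C(C)=C/[Al](C)C)C[C@@H](C)CCCc1ccoc1 | intermediate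
22 | dimethylaluminium (1E,4R,6S)-1-(chlorozincio)-9-(furan-3-yl)-2,6-dimethylnon-1-en-4-olate | C[Al](C)O[C@@H](C/C(C)=C/[Zn]Cl)C[C@@H](C)CCCc1ccoc1 | intermediate
23 | dimethylaluminium (3E,6R,8S)-1,11-di(furan-3-yl)-4,8-dimethylundec-3-en-6-olate | C[Al](C)O[C@@H](C/C(C)=C/CCc1ccoc1)C[C@@H](C)CCCc1ccoc1 | intermediate
24 | (3E,6R,8S)-1,11-di(furan-3-yl)-4,8-dimethylundec-3-en-6-ol | O[C@@H](C/C(C)=C/CCc1ccoc1)C[C@@H](C)CCCc1ccoc1 | intermediate
25 | (3E,6R,8S)-1,11-di(furan-3-yl)-4,8-dimethylundec-3-en-6-yl acetate | CC(=O)O[C@@H](C/C(C)=C/CCc1ccoc1)C[C@@H](C)CCCc1ccoc1 | target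

**Step count**

Total: 11 steps. Longest linear sequence: 9 steps (steps 1–7, 10 and 11); steps 8 and 9 form the side branch.

**Steps most likely to fail**

Step 10. Three processes could erode it:
- methyl groups left on aluminium or zinc may transfer to the alkylpalladium intermediate;
- the 2-(furan-3-yl)ethylpalladium iodide may undergo β-hydride elimination before it is intercepted;
- the alkenylmetal may isomerise from E to Z with help from the neighbouring alkoxide at the coupling temperature.

The fallback reverses the polarity of the coupling while forming the same two bonds. It sets out from 13. The same methylalumination (AlMe3, Cp2ZrCl2, CH2Cl2, rt) is quenched with I2 in THF at −30 °C to give (1E,4R,6S)-9-(furan-3-yl)-1-iodo-2,6-dimethylnon-1-en-4-ol F1. Iodide 18 is converted with activated Zn and LiCl in THF into [2-(furan-3-yl)ethyl]zinc iodide F2. Negishi coupling of F1 with an excess of F2 (PdCl2(dppf), dppf = 1,1'-bis(diphenylphosphino)ferrocene, THF, rt) comes back to the route at 24; the excess covers any loss to the free hydroxyl.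

Step 7. Catalyst control over the facial selectivity may be incomplete with an unbranched aliphatic aldehyde, which would give a mixture of C4 epimers that is hard to separate. Acid-promoted condensation between furan and aldehyde is a second way to lose material. The fallback sets the carbinol centre by epoxide resolution instead, and sets out from 10:
- Corey–Chaykovsky methylenation (Me3SI, NaH, DMSO/THF, 0 °C) gives 2-[(2S)-5-(furan-3-yl)-2-methylpentyl]oxirane F3 as both epimers at the oxirane carbon.
- Hydrolytic kinetic resolution follows, with (R,R)-N,N'-bis(3,5-di-tert-butylsalicylidene)cyclohexane-1,2-diaminocobalt acetate (the trivalent cobalt complex; the enantiomer that hydrolyses the (S)-configured oxirane) and 0.55 equiv H2O. It should leave (2R)-2-[(2S)-5-(furan-3-yl)-2-methylpentyl]oxirane F4 and convert the other epimer into (2S,4S)-7-(furan-3-yl)-4-methylheptane-1,2-diol F5, which is removed by chromatography.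
- Opening of F4 at its terminal carbon with LiC≡CH·H2NCH2CH2NH2 in DMSO at rt comes back to the route at 13.

Step 4. Oxidative addition of zerovalent palladium into the electron-rich C–Br bond of 3-bromofuran may be slow, so that protodezincation and β-hydride elimination of the alkyl partner outrun the coupling. The fallback makes the C11–furan bond by carbonyl addition and then removes the extra oxygen. It sets out from 4:
- Dess–Martin oxidation gives aldehyde 3.
- Furan-3-yllithium 15 (from 6, n-BuLi, THF, −78 °C) is added to give (4S)-6-[(tert-butyldimethylsilyl)oxy]-1-(furan-3-yl)-4-methylhexan-1-ol F6 as both C1 epimers.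
- Acylation with 1,1'-thiocarbonyldiimidazole (CH2Cl2, rt) gives O-[(4S)-6-[(tert-butyldimethylsilyl)oxy]-1-(furan-3-yl)-4-methylhexyl] 1H-imidazole-1-carbothioate F7.
- Barton–McCombie deoxygenation (Bu3SnH, azobisisobutyronitrile, toluene, 80 °C) comes back to the route at 8.

**Further compounds**

F1 | step 10 | (1E,4R,6S)-9-(furan-3-yl)-1-iodo-2,6-dimethylnon-1-en-4-ol | O[C@@H](C/C(C)=C/I)C[C@@H](C)CCCc1ccoc1
F2 | step 10 | [2-(furan-3-yl)ethyl]zinc iodide | I[Zn]CCc1ccoc1
F3 | step 7 | 2-[(2S)-5-(furan-3-yl)-2-methylpentyl]oxirane (both epimers at the oxirane carbon) | C1OC1C[C@@H](C)CCCc2ccoc2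
F4 | step 7 | (2R)-2-[(2S)-5-(furan-3-yl)-2-methylpentyl]oxirane | O1C[C@H]1C[C@@H](C)CCCc2ccoc2
F5 | step 7 | (2S,4S)-7-(furan-3-yl)-4-methylheptane-1,2-diol | OC[C@@H](O)C[C@@H](C)CCCc1ccoc1
F6 | step 4 | (4S)-6-[(tert-butyldimethylsilyl)oxy]-1-(furan-3-yl)-4-methylhexan-1-ol (both C1 epimers) | C[C@@H](CCC(O)c1ccoc1)CCO[Si](C)(C)C(C)(C)C
F7 | step 4 | O-[(4S)-6-[(tert-butyldimethylsilyl)oxy]-1-(furan-3-yl)-4-methylhexyl] 1H-imidazole-1-carbothioate | C[C@@H](CCC(OC(=S)n1ccnc1)c2ccoc2)CCO[Si](C)(C)C(C)(C)C
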